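Slowness here is counted per catalyst. Catalyst-time is the loading of free catalyst multiplied by the clock, and each turn of the cycle (turnover) costs an amount of it.

| flask | starting material | coupling partner | free catalyst | remark | time |
|---|---|---|---|---|---|
| ochre | 0.42 M | 5 equiv | 4.4 mol% | run made earlier |  |
| green | 0.42 M | 5 equiv | 11 mol% | run made earlier |  |
| dusk | 0.42 M | 5.00 equiv | 14 mol% |  | 6.0 min |
| autumn | 0.42 M | 5.00 equiv | 5 mol% |  | 6.0 min |

| run | time / min | target / % |
|---|---|---|
| ochre | 0.417 | 1.3 |
| ochre | 1.00 | 6.6 |
| ochre | 2.00 | 12.8 |
| ochre | 3.00 | 18.5 |
| ochre | 4.00 | 25.8 |
| green | 0.833 | 10.9 |
| green | 1.50 | 22.4 |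
| green | 2.50 | 35.1 |
| green | 3.00 | 44.0 |
| green | 4.00 | 56.9 |

(scatter of a reading: 1 percentage point)

- what was read earlier has a scatter of 1 percentage point, one standard deviation
- a reading or a percentage of target counts all its forms, free or not

1. which of the two ends with the higher amount of target, in percent of the starting material charged ("neither" if they lie within 2 percentage points) (dusk / autumn / neither)
2. target at the end, in percent of the starting material charged, dusk
3. target at the end, in percent of the starting material charged, autumn

Take the main step first, with a fixed cycle time, the reciprocal of the turnover frequency. Ochre's last reading stands at 0.176 min of catalyst-time and gives a cycle time of 0.682 min. Dusk, at 0.840 min, then asks for 123% of the charge, more than the charge holds. Autumn, at 0.300 min, asks for 44.0%.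

Now add one process: the catalyst has to capture starting material, and that wait lengthens as [starting material] falls. Let x be the fraction of the charge that has become target, and treat the remainder as unreacted starting material. Integrating the cycle time gives catalyst-time as a fixed part times x, plus a capture time times the natural logarithm of the reciprocal of the remainder. The last readings of ochre and green, 0.440 min for green, give two such equations. They yield a fixed part of 0.355 min and a capture time of 0.282 min, the wait per cycle at charged [starting material], both read with the scatter of the readings. Solving the equation brings dusk down to 85.0% and autumn to 41.7%.

A start-up lag may come last: ochre's first reading lies 1.6 percentage points below the line reckoned with the starting cycle, against a scatter of 1 point, and the reckoning adds no correction for it.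

The forecast names dusk as higher, with 94% for dusk (range 82% to 100%) and 43% for autumn (range 38% to 47%), noting that “the rate must fall as starting material runs out”. For dusk it stands higher than the reckoning above.

The flasks give 85.7% in dusk and 41.4% in autumn, so dusk ends higher.

    starting material + free catalyst → catalyst intermediate A (k = 12.0 M⁻¹ min⁻¹)
    coupling partner + catalyst intermediate A → catalyst intermediate B (k = 6.50 M⁻¹ min⁻¹)
    catalyst intermediate B → catalyst intermediate C (k = 300 min⁻¹)
    catalyst intermediate C → free catalyst + target (k = 2.80 min⁻¹)
    crystals ⇌ target, rate k5*(cs5 - [target]) while solid is left; crystals form when [target] > cs5 (solubility = 0.240 M, k = 12.0 min⁻¹)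
    coupling partner + free catalyst + target → free catalyst + over-reaction product (k = 0.0760 M⁻² min⁻¹)

The gap comes from the loading: autumn given dusk's loading goes from 41.4% to 85.7%. Yet dusk holds 2.80 times autumn's catalyst and 2.07 times its target. With the capture time of 0.282 min and 10.1% of the starting material left at the end of dusk, dusk's cycle reckons to 3.15 min there against 0.637 min at the start, and the forecast for dusk stands 8.3 points high.

The neighbour like autumn but charged with 20 mol% has 1.20 min of catalyst-time, and the capture time 0.282 min reckons it to 95.3%. That flask gives 94.5%.

The runs were generated by integration with constants of no real substance, and the scatter is random.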